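Ring A is disconnected at C6–C7 (chromone numbering). A 4-pyranone that already carries ring B holds two enol-ether arms on its C4a=C8a bond: a Z silyl enol ether (C5=C6, prenyl on C6) and a bis-silyl ketene acetal (C8=C7). Heating should close this hexatriene by 6π electrocyclisation and expel silanol, so one operation builds ring A with both oxygens and the C6 prenyl group in place. The step exploits the 1,3-dioxygenated C5–C6–C7 segment of ring A, whose central carbon bears the prenyl group. The precursor is the fully substituted pyranone 18, assembled from an arylacetic acid, pentane-2,4-dione, prenyl bromide and CO2.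

Key step: step 10

Remark: Ar = 3,4-bis(methoxymethoxy)-5-(3-methylbut-2-en-1-yl)phenyl; ring A atoms carry chromone numbering; 5 (E/Z mixture) and 19 (racemic at C6) hold the only undefined stereo-elements, and neither survives into 22, which has no stereocentre.

Step 1
Reactants: 1 3-bromo-4,5-dihydroxybenzaldehyde
Product: 2 3-bromo-4,5-bis(methoxymethoxy)benzaldehyde
Conditions: MOMCl, iPr2NEt, CH2Cl2, 0 °C → rt
Reagents that add atoms: chloromethyl methyl ether, COCCl
Why: O-alkylation of both phenols (MOM ether formation) under amine base should be clean because the aldehyde and the aryl bromide are inert to these conditions.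

Step 2
Reactants: 2 3-bromo-4,5-bis(methoxymethoxy)benzaldehyde; 3 tributyl(3-methylbut-2-en-1-yl)stannane
Product: 4 3,4-bis(methoxymethoxy)-5-(3-methylbut-2-en-1-yl)benzaldehyde (ArCHO)
Conditions: Pd(PPh3)4 (5 mol %), DMF, 100 °C
Reagents that add atoms: none
Why: Stille coupling under zerovalent palladium catalysis should give the linear prenyl arene, since reductive elimination takes place at the unhindered primary terminus of the prenyl–palladium intermediate, and the neutral conditions spare the aldehyde and the MOM ethers.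

Step 3
Reactants: 4 3,4-bis(methoxymethoxy)-5-(3-methylbut-2-en-1-yl)benzaldehyde
Product: 6 Ar-acetonitrile (ArCH2CN), via N-(1-tosylvinyl)formamide 5 (not isolated)
Conditions: TosMIC, KOtBu, DME, −40 °C; then MeOH, 65 °C
Reagents that add atoms: p-toluenesulfonylmethyl isocyanide, Cc1ccc(cc1)S(=O)(=O)C[N+]#[C-]
Why: Van Leusen reductive cyanation: the TosMIC anion adds to the aldehyde, the oxazoline opens to 5, and methanolysis with loss of sulfinate and methyl formate gives the one-carbon-homologated nitrile under basic conditions that MOM ethers and the prenyl group tolerate.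

Step 4
Reactants: 6 Ar-acetonitrile
Product: 7 Ar-acetic acid (ArCH2CO2H)
Conditions: KOH, EtOH–H2O, 85 °C; then 1 M KHSO4 to pH 4, 0 °C
Reagents that add atoms: potassium hydroxide, [K+].[OH-]; water, O
Why: Alkaline nitrile hydrolysis to the carboxylate followed by cold, mildly acidic work-up should give the arylacetic acid, since MOM ethers and the trisubstituted alkene are stable to hydroxide and to a brief exposure to pH 4.

Step 5
Reactants: 7 Ar-acetic acid; 8 pentane-2,4-dione
Product: 10 3-(Ar-acetyl)pentane-2,4-dione, via arylacetyl chloride 9 (not isolated)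
Conditions: 1-chloro-N,N,2-trimethylprop-1-en-1-amine, CH2Cl2, 0 °C; then 8, MgCl2, pyridine, CH2Cl2, 0 °C → rt
Reagents that add atoms: none
Why: The chloroenamine makes the acid chloride without releasing HCl (so the MOM ethers survive), and the magnesium enolate of the diketone is then C-acylated (MgCl2–amine soft-enolisation acylation) to the enolised triacylmethane.

Step 6
Reactants: 10 3-(Ar-acetyl)pentane-2,4-dione
Product: 12 3-acetyl-5-Ar-2-methyl-4H-pyran-4-one, via enaminone 11 (not isolated)
Conditions: Me2NCH(OMe)2 (1.1 equiv), PhMe, 70 °C; then AcOH, 70 °C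
Reagents that add atoms: N,N-dimethylformamide dimethyl acetal, COC(OC)N(C)C
Why: The amide acetal condenses at the most acidic remaining CH2 (benzylic, next to a carbonyl) to give enaminone 11, whose enol oxygen adds to the aminomethylene carbon and expels dimethylamine (enaminone cyclocondensation, as with 2-acyl-1,3-diones); because the two acetyl groups are equivalent only one pyranone can form.

Step 7
Reactants: 12 3-acetyl-5-Ar-2-methyl-4H-pyran-4-one; 13 1-bromo-3-methylbut-2-ene
Product: 15 5-Ar-2-methyl-3-(5-methylhex-4-enoyl)-4H-pyran-4-one, via dilithium dianion 14 (not isolated)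
Conditions: LiN(iPr)2 (2.2 equiv), THF, −78 → −20 °C; then 13 (1.0 equiv), −78 → −30 °C; NH4Cl (aq)
Reagents that add atoms: none
Why: In the dianion the lateral (vinylogous) carbon is the stabilised site and the acetyl enolate carbon is the last-formed and most nucleophilic one, so one equivalent of prenyl bromide should alkylate the acetyl terminus by SN2 (polyanion alkylation as with β-dicarbonyl dianions).

Step 8
Reactants: 15 5-Ar-2-methyl-3-(5-methylhex-4-enoyl)-4H-pyran-4-one
Product: 17 [5-Ar-3-(5-methylhex-4-enoyl)-4-oxo-4H-pyran-2-yl]acetic acid, via lithium dienolate 16 (not isolated)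
Conditions: LiN(SiMe3)2 (1.2 equiv), THF, −78 → −40 °C; CO2 (g), −78 °C; then 0.5 M HCl to pH 4, 0 °C
Reagents that add atoms: carbon dioxide, O=C=O
Why: The 2-methyl group, vinylogous to both the ring carbonyl and the side-chain ketone, is the most acidic site, so lateral metalation–carboxylation should place CO2 on its terminal carbon, and any β-keto acid from the minor ketone enolate decarboxylates back to 15 on work-up.

Step 9
Reactants: 17 [5-Ar-3-(5-methylhex-4-enoyl)-4-oxo-4H-pyran-2-yl]acetic acid
Product: 18 5-Ar-2-[2,2-bis(tert-butyldimethylsilyloxy)ethenyl]-3-[(1Z)-1-(tert-butyldimethylsilyloxy)-5-methylhexa-1,4-dien-1-yl]-4H-pyran-4-one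
Conditions: TBSOTf (3.5 equiv), Et3N (6 equiv), CH2Cl2, −78 → 0 °C; pentane extraction, no chromatography
Reagents that add atoms: tert-butyldimethylsilyl trifluoromethanesulfonate, CC(C)(C)[Si](C)(C)OS(=O)(=O)C(F)(F)F
Why: Soft enolisation with silyl triflate and amine should turn the acid into the bis-silyl ketene acetal and the ketone into its silyl enol ether, Z because allylic strain keeps the chain away from the pyranone as with aryl alkyl ketones, and the third silyl group is expected on the exposed carboxyl oxygen because the C4 oxygen is buried between the aryl ring and the neighbouring arm.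

Step 10
Reactants: 18 5-Ar-2-[2,2-bis(tert-butyldimethylsilyloxy)ethenyl]-3-[(1Z)-1-(tert-butyldimethylsilyloxy)-5-methylhexa-1,4-dien-1-yl]-4H-pyran-4-one
Product: 20 3-Ar-5,7-bis(tert-butyldimethylsilyloxy)-6-(3-methylbut-2-en-1-yl)-4H-chromen-4-one, via 6,7-dihydrochromenone 19 (not isolated)
Conditions: N-(tert-butyldimethylsilyl)-N-methyltrifluoroacetamide (2 equiv), degassed PhMe (0.02 M), 120 °C, sealed tube
Reagents that add atoms: none
Why: Proposed new method: the pyranone double bond locks the triene C7=C8–C8a=C4a–C5=C6 in the cisoid arrangement, so thermal disrotatory 6π electrocyclisation should join C6 to C7 and give cyclohexadiene 19, from which 1,2-elimination of tert-butyldimethylsilanol across C6–C7, pushed by the oxygen that stays on C7, makes ring A aromatic. The closest known reaction type is the thermal 6π-electrocyclisation–elimination benzannulation of 2,3-dialkenyl heteroarenes and of silyloxy-substituted hexatrienes. Ring A is closed as a six-membered carbocycle by 6π (disrotatory) closure, and no stereocentre has to be controlled because the C6 centre of 19 is erased on aromatisation. The only selectivity required is which atoms bond: C8 cannot reach the C5 carbon without making a four-membered ring, neither carbonyl group is free to act as an electrophile or enolate, and the Z enol ether puts hydrogen rather than the prenyl chain on the inner face of the C6 terminus. Conjugation of the ketene acetal with the C4 carbonyl polarises the triene (C7 electron-poor, C6 electron-rich), which should lower the barrier, and the silyl amide captures the liberated silanol before it can protonate unreacted ketene acetal.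

Step 11
Reactants: 20 3-Ar-5,7-bis(tert-butyldimethylsilyloxy)-6-(3-methylbut-2-en-1-yl)-4H-chromen-4-one
Product: 22 isoangustone A, via bis-MOM diol 21 (not isolated)
Conditions: KHF2, MeOH–THF, rt; then 3 M HCl (aq), 40 °C
Reagents that add atoms: none
Why: Fluoride-mediated desilylation removes the two aryl silyl ethers, which are activated as vinylogous silyl esters of the chromone carbonyl, and acid-catalysed solvolysis of the MOM acetals in methanol then frees the catechol at a temperature at which ortho-prenyl phenols should not yet cyclise to chromans.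

Compound list (Ar = 3,4-bis(methoxymethoxy)-5-(3-methylbut-2-en-1-yl)phenyl)
1 | 3-bromo-4,5-dihydroxybenzaldehyde | O=Cc1cc(O)c(O)c(Br)c1 | starting material
2 | 3-bromo-4,5-bis(methoxymethoxy)benzaldehyde | COCOc1cc(C=O)cc(Br)c1OCOC | intermediate
3 | tributyl(3-methylbut-2-en-1-yl)stannane | CCCC[Sn](CCCC)(CCCC)CC=C(C)C | starting material
4 | 3,4-bis(methoxymethoxy)-5-(3-methylbut-2-en-1-yl)benzaldehyde | COCOc1cc(C=O)cc(CC=C(C)C)c1OCOC | intermediate
5 | N-[2-Ar-1-(4-methylbenzenesulfonyl)ethenyl]formamide (E/Z mixture, present as its potassium salt) | O=CNC(=Cc1cc(OCOC)c(OCOC)c(CC=C(C)C)c1)S(=O)(=O)c1ccc(C)cc1 | intermediate (not isolated)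
6 | Ar-acetonitrile | N#CCc1cc(OCOC)c(OCOC)c(CC=C(C)C)c1 | intermediate
7 | Ar-acetic acid | OC(=O)Cc1cc(OCOC)c(OCOC)c(CC=C(C)C)c1 | intermediate
8 | pentane-2,4-dione | CC(=O)CC(C)=O | starting material
9 | Ar-acetyl chloride | ClC(=O)Cc1cc(OCOC)c(OCOC)c(CC=C(C)C)c1 | intermediate (not isolated)
10 | 3-(Ar-acetyl)pentane-2,4-dione (enolised triacylmethane) | CC(=O)C(C(C)=O)C(=O)Cc1cc(OCOC)c(OCOC)c(CC=C(C)C)c1 | intermediate
11 | 3-[(2E)-2-Ar-3-(dimethylamino)prop-2-enoyl]pentane-2,4-dione | CC(=O)C(C(C)=O)C(=O)/C(=C/N(C)C)c1cc(OCOC)c(OCOC)c(CC=C(C)C)c1 | intermediate (not isolated)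
12 | 3-acetyl-5-Ar-2-methyl-4H-pyran-4-one | CC(=O)c1c(C)occ(-c2cc(OCOC)c(OCOC)c(CC=C(C)C)c2)c1=O | intermediate
13 | 1-bromo-3-methylbut-2-ene (prenyl bromide) | CC(C)=CCBr | starting material
14 | dilithium dianion of 12 (lateral methylene and acetyl enolate) | [Li+].[Li+].C=C([O-])C1=C([O-])C(c2cc(OCOC)c(OCOC)c(CC=C(C)C)c2)=COC1=C | intermediate (not isolated)
15 | 5-Ar-2-methyl-3-(5-methylhex-4-enoyl)-4H-pyran-4-one | CC(C)=CCCC(=O)c1c(C)occ(-c2cc(OCOC)c(OCOC)c(CC=C(C)C)c2)c1=O | intermediate
16 | lithium dienolate of 15 (2-methylene-2H-pyran-4-olate) | [Li+].C=C1OC=C(c2cc(OCOC)c(OCOC)c(CC=C(C)C)c2)C([O-])=C1C(=O)CCC=C(C)C | intermediate (not isolated)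
17 | [5-Ar-3-(5-methylhex-4-enoyl)-4-oxo-4H-pyran-2-yl]acetic acid | CC(C)=CCCC(=O)c1c(CC(=O)O)occ(-c2cc(OCOC)c(OCOC)c(CC=C(C)C)c2)c1=O | intermediate
18 | 5-Ar-2-[2,2-bis(tert-butyldimethylsilyloxy)ethenyl]-3-[(1Z)-1-(tert-butyldimethylsilyloxy)-5-methylhexa-1,4-dien-1-yl]-4H-pyran-4-one | CC(C)(C)[Si](C)(C)OC(O[Si](C)(C)C(C)(C)C)=Cc1occ(-c2cc(OCOC)c(OCOC)c(CC=C(C)C)c2)c(=O)c1/C(O[Si](C)(C)C(C)(C)C)=C/CC=C(C)C | intermediate (key-step precursor)
19 | rac-3-Ar-5,7,7-tris(tert-butyldimethylsilyloxy)-6-(3-methylbut-2-en-1-yl)-6,7-dihydro-4H-chromen-4-one | CC(C)=CCC1C(O[Si](C)(C)C(C)(C)C)=C2C(=O)C(c3cc(OCOC)c(OCOC)c(CC=C(C)C)c3)=COC2=CC1(O[Si](C)(C)C(C)(C)C)O[Si](C)(C)C(C)(C)C | intermediate (not isolated)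
20 | 3-Ar-5,7-bis(tert-butyldimethylsilyloxy)-6-(3-methylbut-2-en-1-yl)-4H-chromen-4-one | CC(C)=CCc1cc(-c2coc3cc(O[Si](C)(C)C(C)(C)C)c(CC=C(C)C)c(O[Si](C)(C)C(C)(C)C)c3c2=O)cc(OCOC)c1OCOC | intermediate (key-step product)
21 | 3-Ar-5,7-dihydroxy-6-(3-methylbut-2-en-1-yl)-4H-chromen-4-one | CC(C)=CCc1cc(-c2coc3cc(O)c(CC=C(C)C)c(O)c3c2=O)cc(OCOC)c1OCOC | intermediate (not isolated)
22 | isoangustone A, 3-[3,4-dihydroxy-5-(3-methylbut-2-en-1-yl)phenyl]-5,7-dihydroxy-6-(3-methylbut-2-en-1-yl)-4H-chromen-4-one | CC(C)=CCc1cc(-c2coc3cc(O)c(CC=C(C)C)c(O)c3c2=O)cc(O)c1O | target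

Total step count: 11. Longest linear sequence: 11 steps (1 to 22).

Steps most likely to fail

Step 10 (key step). The crowded triene may not reach the coplanar cisoid geometry needed for disrotatory closure, because the inner silyloxy group of the ketene acetal presses against the neighbouring arm. Protodesilylation or silyl transfer could then outrun cyclisation. The fallback uses known chemistry and sets out from acid 17. Esterification with Me3SiCHN2 gives methyl [5-Ar-3-(5-methylhex-4-enoyl)-4-oxo-4H-pyran-2-yl]acetate F1. Mg(OMe)2 in MeOH at 65 °C then closes ring A by intramolecular Claisen condensation of the ketone α-carbon (C6) onto the ester carbonyl (C7). This is the polar ring closure by which 3,5-dioxo esters give phloroglucinols and (2-acylaryl)acetates give naphthalene-1,3-diols. Tautomerisation gives diol 21, where the route is rejoined for the acid stage of step 11.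

Step 9. After removal of the very acidic lateral proton, the third silyl group may be delivered to the ring carbonyl oxygen instead of the carboxyl oxygen. That would leave a cross-conjugated 2-alkylidene-2H-pyran silyl ether with no hexatriene. The ketene acetal may also lose a silyl group by hydrolysis during isolation. The fallback drops silyl masking altogether and sets out from ketone 15. NaH and diethyl carbonate in THF at 65 °C ethoxycarbonylate the lateral methyl group to ethyl [5-Ar-3-(5-methylhex-4-enoyl)-4-oxo-4H-pyran-2-yl]acetate F2. Under the same basic conditions F2 undergoes the Claisen ring closure, and the route is rejoined at 21.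

Step 7. Incomplete second deprotonation would divert the prenyl bromide to the lateral carbon, and excess electrophile would over-alkylate. The fallback makes the side-chain ketone by acyl substitution instead of enolate alkylation and sets out from acid 7. Acid chloride 9, prepared as in step 5, C-acylates N-methoxy-N-methyl-3-oxobutanamide (MgCl2, pyridine) to 2-acetyl-4-Ar-N-methoxy-N-methyl-3-oxobutanamide F3. DMF dimethyl acetal converts F3 into (4E)-2-acetyl-4-Ar-5-(dimethylamino)-N-methoxy-N-methyl-3-oxopent-4-enamide F4, which cyclises to 5-Ar-N-methoxy-N,2-dimethyl-4-oxo-4H-pyran-3-carboxamide F5. Addition of (4-methylpent-3-en-1-yl)magnesium bromide F6 (from 5-bromo-2-methylpent-2-ene and Mg) in THF at −78 °C gives ketone 15, where the route is rejoined.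

Further compounds
F1 | step 10 | methyl [5-Ar-3-(5-methylhex-4-enoyl)-4-oxo-4H-pyran-2-yl]acetate | COC(=O)Cc1occ(-c2cc(OCOC)c(OCOC)c(CC=C(C)C)c2)c(=O)c1C(=O)CCC=C(C)C
F2 | step 9 | ethyl [5-Ar-3-(5-methylhex-4-enoyl)-4-oxo-4H-pyran-2-yl]acetate | CCOC(=O)Cc1occ(-c2cc(OCOC)c(OCOC)c(CC=C(C)C)c2)c(=O)c1C(=O)CCC=C(C)C
F3 | step 7 | 2-acetyl-4-Ar-N-methoxy-N-methyl-3-oxobutanamide | CON(C)C(=O)C(C(C)=O)C(=O)Cc1cc(OCOC)c(OCOC)c(CC=C(C)C)c1
F4 | step 7 | (4E)-2-acetyl-4-Ar-5-(dimethylamino)-N-methoxy-N-methyl-3-oxopent-4-enamide | CON(C)C(=O)C(C(C)=O)C(=O)/C(=C/N(C)C)c1cc(OCOC)c(OCOC)c(CC=C(C)C)c1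
F5 | step 7 | 5-Ar-N-methoxy-N,2-dimethyl-4-oxo-4H-pyran-3-carboxamide | CON(C)C(=O)c1c(C)occ(-c2cc(OCOC)c(OCOC)c(CC=C(C)C)c2)c1=O
F6 | step 7 | (4-methylpent-3-en-1-yl)magnesium bromide | CC(C)=CCC[Mg]Br
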